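**Retrosynthetic overview**
1. Target ⇒ bis‑TBS ether 24 (buffered fluoride at the end) ⇒ (S)‑allylic alcohol 21 + angelic acid 22 (mixed‑anhydride esterification).
2. Prenyl terminus of 21 ⇒ allyl carbinol 20 by cross‑metathesis with 2‑methyl‑2‑butene.
3. Key C–C bond (C3–C4 of the heptadienyl chain): asymmetric carbonyl allylation of 2‑arylacrolein 15 with B‑allyldiisopinocampheylborane, which sets the (S) centre.
4. Enal 15 ⇒ Mannich methylenation of arylacetaldehyde 13 ⇐ oxidative cleavage of allylarene 11 ⇐ Claisen rearrangement; the oxygenation pattern comes from 2,6‑dimethoxytoluene (formylation, Dakin, oxidative demethylation, reduction).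
5. No ring is formed; the benzene ring is carried through from 1.

Assumption: the SMILES is read as the (3S) carbinol with a (Z)‑2‑methylbut‑2‑enoate (angelate); TBS = tert‑butyldimethylsilyl, Ipc = isopinocampheyl from (+)‑α‑pinene, "aryl" in short names = 2,5‑bis(TBS‑oxy)‑3‑methoxy‑4‑methylphenyl.

**Route**

Step 1
Reactants: 1 2,6‑dimethoxytoluene
Product: 3 2,4‑dimethoxy‑3‑methylbenzaldehyde, via iminium salt 2 (not isolated)
Conditions: POCl3, DMF, 0 → 90 °C; then ice‑water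
Reagents that add atoms: N,N‑dimethylformamide CN(C)C=O (formyl carbon); water O (carbonyl oxygen)
Why: Vilsmeier–Haack formylation occurs only at the position ortho to one methoxy and para to the other (the two such positions are equivalent by symmetry).

Step 2
Reactants: 3 2,4‑dimethoxy‑3‑methylbenzaldehyde
Product: 5 2,4‑dimethoxy‑3‑methylphenol, via aryl formate 4 (not isolated)
Conditions: mCPBA, CH2Cl2, 0 °C → rt; then K2CO3 (cat.), MeOH, rt
Reagents that add atoms: 3‑chloroperoxybenzoic acid OOC(=O)c1cccc(Cl)c1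
Why: Baeyer–Villiger (Dakin‑type) oxidation, in which the electron‑rich aryl group migrates, followed by methanolysis of the formate.

Step 3
Reactants: 5 2,4‑dimethoxy‑3‑methylphenol
Product: 6 1‑(allyloxy)‑2,4‑dimethoxy‑3‑methylbenzene
Conditions: allyl bromide, K2CO3, acetone, reflux
Reagents that add atoms: allyl bromide C=CCBr
Why: Williamson ether synthesis on a phenoxide with a primary allylic halide.

Step 4
Reactants: 6 1‑(allyloxy)‑2,4‑dimethoxy‑3‑methylbenzene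
Product: 8 6‑allyl‑2,4‑dimethoxy‑3‑methylphenol, via dienone 7 (not isolated)
Conditions: N,N‑diethylaniline, 195 °C, Ar
Reagents that add atoms: none
Why: Aromatic Claisen rearrangement delivers the allyl group to the only free ortho position (the other ortho and the para position carry OMe), then the dienone tautomerises.

Step 5
Reactants: 8 6‑allyl‑2,4‑dimethoxy‑3‑methylphenol
Product: 9 5‑allyl‑3‑methoxy‑2‑methyl‑1,4‑benzoquinone
Conditions: PhI(OAc)2, MeCN/H2O (4:1), 0 °C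
Reagents that add atoms: water O
Why: Hypervalent‑iodine oxidative demethylation of a p‑methoxyphenol; water adds at the methoxy‑bearing para carbon and methanol is expelled to give the p‑quinone.

Step 6
Reactants: 9 5‑allyl‑3‑methoxy‑2‑methyl‑1,4‑benzoquinone
Product: 10 5‑allyl‑3‑methoxy‑2‑methylbenzene‑1,4‑diol
Conditions: Na2S2O4, EtOAc/H2O, rt, Ar
Reagents that add atoms: none
Why: Dithionite reduction of a quinone to its hydroquinone is fast and leaves the allyl group untouched.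

Step 7
Reactants: 10 5‑allyl‑3‑methoxy‑2‑methylbenzene‑1,4‑diol
Product: 11 1‑allyl‑2,5‑bis(tert‑butyldimethylsilyloxy)‑3‑methoxy‑4‑methylbenzene
Conditions: TBSCl, imidazole, DMAP (cat.), DMF, 40 °C
Reagents that add atoms: tert‑butyldimethylsilyl chloride CC(C)(C)[Si](C)(C)Cl
Why: Corey silylation of both phenols gives ethers that survive the following steps and come off later with buffered fluoride.

Step 8
Reactants: 11 1‑allyl‑2,5‑bis(tert‑butyldimethylsilyloxy)‑3‑methoxy‑4‑methylbenzene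
Product: 13 2‑[2,5‑bis(tert‑butyldimethylsilyloxy)‑3‑methoxy‑4‑methylphenyl]acetaldehyde, via diol 12 (not isolated)
Conditions: OsO4 (2 mol%), NaIO4, 2,6‑lutidine, dioxane/H2O (3:1), rt
Reagents that add atoms: osmium tetroxide O=[Os](=O)(=O)=O (oxygen donor, re‑formed by sodium periodate [Na+].[O-]I(=O)(=O)=O)
Why: Lemieux–Johnson oxidation (dihydroxylation, then periodate glycol cleavage) converts the terminal alkene into the arylacetaldehyde under buffered, near‑neutral conditions.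

Step 9
Reactants: 13 2‑[2,5‑bis(tert‑butyldimethylsilyloxy)‑3‑methoxy‑4‑methylphenyl]acetaldehyde
Product: 15 2‑[2,5‑bis(tert‑butyldimethylsilyloxy)‑3‑methoxy‑4‑methylphenyl]prop‑2‑enal, via Mannich base 14 (not isolated)
Conditions: CH2=NMe2+ I− (Eschenmoser's salt), Et3N, CH2Cl2, rt; used at once
Reagents that add atoms: Eschenmoser's salt C=[N+](C)C.[I-]
Why: Intermolecular Mannich reaction of the aldehyde enol with the preformed iminium ion, then E1cB loss of dimethylamine from the acidic benzylic α‑position, gives the α‑methylene aldehyde.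

Step 10 (key step)
Reactants: 15 2‑[2,5‑bis(tert‑butyldimethylsilyloxy)‑3‑methoxy‑4‑methylphenyl]prop‑2‑enal; 16 (−)‑B‑methoxydiisopinocampheylborane; 17 allylmagnesium bromide
Product: 20 (3S)‑2‑[2,5‑bis(tert‑butyldimethylsilyloxy)‑3‑methoxy‑4‑methylphenyl]hexa‑1,5‑dien‑3‑ol, via allylborane 18 (not isolated), via borinate 19 (not isolated)
Conditions: 16 + 17, Et2O, −78 °C → rt; then 15, Et2O, −78 °C; then NaBO3·4H2O, THF/H2O, rt
Reagents that add atoms: none
Why: Brown asymmetric carbonyl allylation through a chair six‑membered transition state; the Ipc groups from (+)‑α‑pinene direct allyl transfer to the Si face of the aldehyde, which gives the (S) carbinol (O > vinyl C > CH2 > H), and the mild perborate work‑up spares the aryl silyl ethers.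

Step 11
Reactants: 20 (3S)‑2‑[2,5‑bis(tert‑butyldimethylsilyloxy)‑3‑methoxy‑4‑methylphenyl]hexa‑1,5‑dien‑3‑ol
Product: 21 (3S)‑2‑[2,5‑bis(tert‑butyldimethylsilyloxy)‑3‑methoxy‑4‑methylphenyl]‑6‑methylhepta‑1,5‑dien‑3‑ol
Conditions: 2‑methyl‑2‑butene (excess), Grubbs II (5 mol%), CH2Cl2, 40 °C
Reagents that add atoms: 2‑methyl‑2‑butene CC=C(C)C
Why: Olefin cross‑metathesis turns the monosubstituted alkene into the prenyl terminus, while the hindered 1,1‑disubstituted aryl alkene is inert and the stereocentre is not touched.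

Step 12
Reactants: 21 (3S)‑2‑[2,5‑bis(tert‑butyldimethylsilyloxy)‑3‑methoxy‑4‑methylphenyl]‑6‑methylhepta‑1,5‑dien‑3‑ol; 22 angelic acid
Product: 24 (3S)‑2‑[2,5‑bis(tert‑butyldimethylsilyloxy)‑3‑methoxy‑4‑methylphenyl]‑6‑methylhepta‑1,5‑dien‑3‑yl (2Z)‑2‑methylbut‑2‑enoate, via mixed anhydride 23 (not isolated)
Conditions: 22, 2,4,6‑Cl3C6H2COCl, Et3N, toluene, rt; then 21, toluene, 80 °C (no DMAP)
Reagents that add atoms: none
Why: Yamaguchi‑type mixed‑anhydride esterification acylates the alcohol at the less hindered angeloyl carbonyl with retention at the carbinol, and leaving out nucleophilic catalysts limits Z → E isomerisation.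

Step 13
Reactants: 24 (3S)‑2‑[2,5‑bis(tert‑butyldimethylsilyloxy)‑3‑methoxy‑4‑methylphenyl]‑6‑methylhepta‑1,5‑dien‑3‑yl (2Z)‑2‑methylbut‑2‑enoate
Product: 25 (3S)‑2‑(2,5‑dihydroxy‑3‑methoxy‑4‑methylphenyl)‑6‑methylhepta‑1,5‑dien‑3‑yl (2Z)‑2‑methylbut‑2‑enoate
Conditions: TBAF, AcOH (1:1), THF, 0 °C, Ar; pH 6 work‑up
Reagents that add atoms: none
Why: Fluoride desilylation of the aryl silyl ethers, buffered with acetic acid so that no free phenoxide can attack or migrate the allylic angelate or be oxidised to the quinone.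

**Compound list**
1 | 2,6‑dimethoxytoluene (1,3‑dimethoxy‑2‑methylbenzene) | COc1cccc(OC)c1C | starting material
2 | (2,4‑dimethoxy‑3‑methylbenzylidene)dimethyliminium dichlorophosphate | COc1ccc(C=[N+](C)C)c(OC)c1C.[O-]P(=O)(Cl)Cl | intermediate
3 | 2,4‑dimethoxy‑3‑methylbenzaldehyde | COc1ccc(C=O)c(OC)c1C | intermediate
4 | 2,4‑dimethoxy‑3‑methylphenyl formate | COc1ccc(OC=O)c(OC)c1C | intermediate
5 | 2,4‑dimethoxy‑3‑methylphenol | COc1ccc(O)c(OC)c1C | intermediate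
6 | 1‑(allyloxy)‑2,4‑dimethoxy‑3‑methylbenzene | C=CCOc1ccc(OC)c(C)c1OC | intermediate
7 | 6‑allyl‑2,4‑dimethoxy‑3‑methylcyclohexa‑2,4‑dien‑1‑one (racemic) | C=CCC1C=C(OC)C(C)=C(OC)C1=O | intermediate
8 | 6‑allyl‑2,4‑dimethoxy‑3‑methylphenol | C=CCc1cc(OC)c(C)c(OC)c1O | intermediate
9 | 5‑allyl‑3‑methoxy‑2‑methyl‑1,4‑benzoquinone | C=CCC1=CC(=O)C(C)=C(OC)C1=O | intermediate
10 | 5‑allyl‑3‑methoxy‑2‑methylbenzene‑1,4‑diol | C=CCc1cc(O)c(C)c(OC)c1O | intermediate
11 | 1‑allyl‑2,5‑bis(tert‑butyldimethylsilyloxy)‑3‑methoxy‑4‑methylbenzene | C=CCc1cc(O[Si](C)(C)C(C)(C)C)c(C)c(OC)c1O[Si](C)(C)C(C)(C)C | intermediate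
12 | 3‑[2,5‑bis(tert‑butyldimethylsilyloxy)‑3‑methoxy‑4‑methylphenyl]propane‑1,2‑diol (racemic) | OCC(O)Cc1cc(O[Si](C)(C)C(C)(C)C)c(C)c(OC)c1O[Si](C)(C)C(C)(C)C | intermediate
13 | 2‑[2,5‑bis(tert‑butyldimethylsilyloxy)‑3‑methoxy‑4‑methylphenyl]acetaldehyde | O=CCc1cc(O[Si](C)(C)C(C)(C)C)c(C)c(OC)c1O[Si](C)(C)C(C)(C)C | intermediate
14 | 2‑[2,5‑bis(tert‑butyldimethylsilyloxy)‑3‑methoxy‑4‑methylphenyl]‑3‑(dimethylamino)propanal (racemic) | CN(C)CC(C=O)c1cc(O[Si](C)(C)C(C)(C)C)c(C)c(OC)c1O[Si](C)(C)C(C)(C)C | intermediate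
15 | 2‑[2,5‑bis(tert‑butyldimethylsilyloxy)‑3‑methoxy‑4‑methylphenyl]prop‑2‑enal | C=C(C=O)c1cc(O[Si](C)(C)C(C)(C)C)c(C)c(OC)c1O[Si](C)(C)C(C)(C)C | intermediate
16 | (−)‑B‑methoxydiisopinocampheylborane (Ipc from (+)‑α‑pinene) | COB([C@@H]1C[C@@H]2C[C@H]([C@H]1C)C2(C)C)[C@@H]1C[C@@H]2C[C@H]([C@H]1C)C2(C)C | starting material
17 | allylmagnesium bromide | C=CC[Mg]Br | starting material
18 | B‑allyldiisopinocampheylborane (Ipc from (+)‑α‑pinene) | C=CCB([C@@H]1C[C@@H]2C[C@H]([C@H]1C)C2(C)C)[C@@H]1C[C@@H]2C[C@H]([C@H]1C)C2(C)C | intermediate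
19 | (3S)‑2‑[2,5‑bis(tert‑butyldimethylsilyloxy)‑3‑methoxy‑4‑methylphenyl]hexa‑1,5‑dien‑3‑yl diisopinocampheylborinate | C=C(c1cc(O[Si](C)(C)C(C)(C)C)c(C)c(OC)c1O[Si](C)(C)C(C)(C)C)[C@H](CC=C)OB([C@@H]1C[C@@H]2C[C@H]([C@H]1C)C2(C)C)[C@@H]1C[C@@H]2C[C@H]([C@H]1C)C2(C)C | intermediate
20 | (3S)‑2‑[2,5‑bis(tert‑butyldimethylsilyloxy)‑3‑methoxy‑4‑methylphenyl]hexa‑1,5‑dien‑3‑ol | C=C(c1cc(O[Si](C)(C)C(C)(C)C)c(C)c(OC)c1O[Si](C)(C)C(C)(C)C)[C@H](CC=C)O | intermediate
21 | (3S)‑2‑[2,5‑bis(tert‑butyldimethylsilyloxy)‑3‑methoxy‑4‑methylphenyl]‑6‑methylhepta‑1,5‑dien‑3‑ol | C=C(c1cc(O[Si](C)(C)C(C)(C)C)c(C)c(OC)c1O[Si](C)(C)C(C)(C)C)[C@H](CC=C(C)C)O | intermediate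
22 | angelic acid, (2Z)‑2‑methylbut‑2‑enoic acid | C/C=C(/C)C(=O)O | starting material
23 | (2Z)‑2‑methylbut‑2‑enoic 2,4,6‑trichlorobenzoic anhydride | C/C=C(/C)C(=O)OC(=O)c1c(Cl)cc(Cl)cc1Cl | intermediate
24 | (3S)‑2‑[2,5‑bis(tert‑butyldimethylsilyloxy)‑3‑methoxy‑4‑methylphenyl]‑6‑methylhepta‑1,5‑dien‑3‑yl (2Z)‑2‑methylbut‑2‑enoate | C=C(c1cc(O[Si](C)(C)C(C)(C)C)c(C)c(OC)c1O[Si](C)(C)C(C)(C)C)[C@H](CC=C(C)C)OC(=O)/C(C)=C\C | intermediate
25 | (3S)‑2‑(2,5‑dihydroxy‑3‑methoxy‑4‑methylphenyl)‑6‑methylhepta‑1,5‑dien‑3‑yl (2Z)‑2‑methylbut‑2‑enoate | C=C(c1cc(O)c(C)c(OC)c1O)[C@H](CC=C(C)C)OC(=O)/C(C)=C\C | target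

**Step count and risks**
Total steps: 13. Longest linear sequence: 13 (1 → 25; compounds 16, 17 and 22 are bought).

Three steps most likely to fail:

Step 9 (Mannich methylenation). Aldehyde 13 can self‑condense and enal 15 can polymerise or dimerise on isolation. The fallback sets out from 13 and comes back at 15, reaching the enal from a storable alcohol. Pinnick oxidation (NaClO2, NaH2PO4, 2‑methyl‑2‑butene, t‑BuOH/H2O) gives [2,5‑bis(tert‑butyldimethylsilyloxy)‑3‑methoxy‑4‑methylphenyl]acetic acid F1. TMSCHN2 in toluene/MeOH gives the methyl arylacetate F2. Aldol‑type hydroxymethylation and dehydration with paraformaldehyde, K2CO3 and Bu4NI in toluene at 80 °C gives the methyl 2‑arylacrylate F3. DIBAL‑H at −78 °C gives the 2‑arylprop‑2‑en‑1‑ol F4. MnO2 in CH2Cl2 then oxidises F4 to 15, and the filtered solution goes straight into step 10.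

Step 10 (asymmetric allylation). The ee may be eroded with this hindered α‑aryl enal, and the oxidative work‑up may attack the aryl silyl ethers. The fallback sets out from 15 and comes back at 20, setting the stereocentre by ketone reduction instead. Addition of allylmagnesium bromide 17 in THF at −78 °C gives the racemic 2‑arylhexa‑1,5‑dien‑3‑ol F5. Dess–Martin periodinane with NaHCO3 in CH2Cl2 at 0 °C gives the 2‑arylhexa‑1,5‑dien‑3‑one F6. Corey–Bakshi–Shibata reduction with (R)‑Me‑CBS and catecholborane in toluene at −78 °C, with the α‑arylvinyl group as the large substituent, gives (S)‑20.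

Step 12 (angeloylation). Acylation of the hindered alcohol may be slow and the angelate may isomerise to the tiglate. The fallback sets out from 21 and comes back at 24, building the Z alkene after the ester bond. DCC/DMAP coupling of 21 with 2‑[bis(2,2,2‑trifluoroethoxy)phosphoryl]propanoic acid in CH2Cl2 gives the phosphonopropanoate ester F7. Still–Gennari olefination of F7 (KHMDS, 18‑crown‑6, THF, −78 °C, then acetaldehyde) gives the Z‑configured 2‑methylbut‑2‑enoate 24.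

**Further compounds**
F1 | step 9 | [2,5‑bis(tert‑butyldimethylsilyloxy)‑3‑methoxy‑4‑methylphenyl]acetic acid | OC(=O)Cc1cc(O[Si](C)(C)C(C)(C)C)c(C)c(OC)c1O[Si](C)(C)C(C)(C)C
F2 | step 9 | methyl [2,5‑bis(tert‑butyldimethylsilyloxy)‑3‑methoxy‑4‑methylphenyl]acetate | COC(=O)Cc1cc(O[Si](C)(C)C(C)(C)C)c(C)c(OC)c1O[Si](C)(C)C(C)(C)C
F3 | step 9 | methyl 2‑[2,5‑bis(tert‑butyldimethylsilyloxy)‑3‑methoxy‑4‑methylphenyl]prop‑2‑enoate | C=C(C(=O)OC)c1cc(O[Si](C)(C)C(C)(C)C)c(C)c(OC)c1O[Si](C)(C)C(C)(C)C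
F4 | step 9 | 2‑[2,5‑bis(tert‑butyldimethylsilyloxy)‑3‑methoxy‑4‑methylphenyl]prop‑2‑en‑1‑ol | C=C(CO)c1cc(O[Si](C)(C)C(C)(C)C)c(C)c(OC)c1O[Si](C)(C)C(C)(C)C
F5 | step 10 | rac‑2‑[2,5‑bis(tert‑butyldimethylsilyloxy)‑3‑methoxy‑4‑methylphenyl]hexa‑1,5‑dien‑3‑ol | C=C(c1cc(O[Si](C)(C)C(C)(C)C)c(C)c(OC)c1O[Si](C)(C)C(C)(C)C)C(O)CC=C
F6 | step 10 | 2‑[2,5‑bis(tert‑butyldimethylsilyloxy)‑3‑methoxy‑4‑methylphenyl]hexa‑1,5‑dien‑3‑one | C=C(c1cc(O[Si](C)(C)C(C)(C)C)c(C)c(OC)c1O[Si](C)(C)C(C)(C)C)C(=O)CC=C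
F7 | step 12 | (3S)‑2‑[2,5‑bis(tert‑butyldimethylsilyloxy)‑3‑methoxy‑4‑methylphenyl]‑6‑methylhepta‑1,5‑dien‑3‑yl 2‑[bis(2,2,2‑trifluoroethoxy)phosphoryl]propanoate (both epimers at the phosphonate carbon) | C=C(c1cc(O[Si](C)(C)C(C)(C)C)c(C)c(OC)c1O[Si](C)(C)C(C)(C)C)[C@H](CC=C(C)C)OC(=O)C(C)P(=O)(OCC(F)(F)F)OCC(F)(F)F
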